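**Target 17:** (3R)-8-hydroxy-3-(11-hydroxyundecyl)-6-methoxy-3,4-dihydroisochromen-1-one. The plan is a 9-step linear route in which arene ring A is closed by aldol aromatisation of an open-chain triketo ester (step 7).

## The problem

Compound 17 is a 3,4-dihydroisocoumarin. Arene ring A (C4a, C5, C6, C7, C8, C8a) is fused along the C4a–C8a bond to δ-lactone ring B (C1, O2, C3, C4, C4a, C8a), and C3 carries an unbranched eleven-carbon chain ending in a primary alcohol.

There is one stereocentre, C3 (R). Nothing else in the molecule can direct it, so it must come from a reagent or catalyst; once set it controls nothing further and only has to survive. In every open-chain precursor this carbinol carbon lies β to a carbonyl group or to the arene, so the C3–O bond must never be ionised or eliminated. Closing the lactone at the acyl carbon C1 rather than at C3 keeps the configuration out of play.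

Ring A carries a free hydroxyl at C8, hydrogen-bonded to the C1 carbonyl, and a methyl ether at C6; the two phenolic oxygens have to be told apart. The lactone opens with hydroxide or alkoxide, and the primary alcohol has to be masked through strongly basic steps and released at the end without harming ring B.

The enabling feature is the oxygen pattern along the path C1–C8a–C8–C7–C6–C5–C4a–C4–C3: oxygen sits on C1, C8, C6 and C3. The one alternating position without oxygen, C4a, is the carbon that would lose its oxygen as water in an aldol condensation. Read as carbonyl groups, the pattern is a 3,5,7-triketo ester oxygenated at C9, in which C8a is a doubly activated methylene and C4a a ketone carbon, so ring A can be closed by forming the C4a–C8a bond.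

## Retrosynthesis

Ring numbering is used for 17 and chain numbering (C1 ester carbon to C20) for the open-chain precursor 12.

**17 ⇒ 15 (through 16).** The acyl–oxygen bond C1–O2 of the lactone and the two O–H bonds (as O–Si) are cut. Forming O2–C3 instead, by displacement or C–H oxidation, would make or break a bond at the stereocentre; closure at C1 leaves the C3–O bond untouched. The precursor 15 is an open-chain methyl benzoate with both alcohols silylated. The forward step asks one acid treatment to remove both silyl groups and let the freed secondary hydroxyl of seco ester 16 displace methanol.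

**15 ⇒ 14.** The O–CH3 bond at the oxygen that becomes the C6 substituent is cut. Carrying this methyl group earlier would mean a methyl enol ether inside the polyketone chain, which would block the enolate chemistry needed to build and fold it. The forward methylation must distinguish two phenols. In 14 one is hydrogen-bonded to the ester carbonyl and the other is para to the ester and more acidic, so a simple alkylation should choose correctly.

**14 ⇒ 12 (key disconnection).** The C4a–C8a bond of ring A is cut, which is the C2–C7 bond of the chain in 12. The neighbouring cuts, C4–C4a or C1–C8a, would start from a preformed arene and need lateral or ortho metalation, phenol differentiation on the ring and a separate chiral electrophile. The aldol cut removes the ring altogether and leaves an acyclic triketo ester with one stereocentre. The forward step must choose the C2-to-C7 aldol over the Claisen mode, over pyranone formation and over loss of the C9 silyloxy group.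

**12 ⇒ 9 + 10 (through 11).** The C6–C7 bond of the chain is cut. This separates the stereogenic lipid part from an achiral C6 piece, methyl 3,5-dioxohexanoate 10, which already holds three of the four carbonyl carbons and reacts at its terminal carbon as trianion 11. A cut at C4–C5 would need two polycarbonyl partners of similar complexity. The acyl donor is the N-methoxy-N-methyl amide 9 rather than a methyl ester: the amide holds the tetrahedral adduct until quench, so the acidic triketone is not formed in the presence of unreacted 11. It is also less prone to α-deprotonation, which would open the way to elimination of the β-silyloxy group.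

**9 ⇒ 8 ⇒ 7.** The O–Si bond at the secondary oxygen and the amide C–N bond are cut. The amide is made first from hydroxy ester 7, where the magnesium alkoxide protects the β-position against elimination. Silylation of 8 then gives 9.

**7 ⇒ 6.** The C3–H bond of the carbinol is cut, leading to β-keto ester 6. Catalytic asymmetric hydrogenation sets the only stereocentre in one step from a prochiral ketone. An auxiliary-based acetate aldol or an allylation–oxidation sequence would need more steps and stoichiometric chirality. The forward step needs high enantioselectivity and tolerance of the remote silyl ether.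

**6 ⇒ 3 + 4 (through 5); 3 ⇒ 1 (through 2).** The C2–C3 bond of the β-keto ester is cut into acyl imidazolide 5 (from acid 3) and the malonate half-ester salt 4. Acid 3 comes from 12-hydroxydodecanoic acid 1 by silylation through bis-silyl compound 2. Compound 1 already holds all twelve carbons of C3 and the side chain with oxygen at both ends, so no C–C bond is needed in the lipid part.

## Roads not taken

**Alternative 1:** Here the O2–C3 bond is cut as an allylic C–H oxidation and the C1'–C2' bond of the side chain as an olefin metathesis.

- **Forward key step:** 2-(but-3-en-1-yl)-4,6-dimethoxybenzoic acid A2 would be treated with Pd(OAc)2, a chiral sulfoxide–oxazoline ligand and benzoquinone. Divalent palladium cleaves the allylic C–H bond at the future C3 and the carboxylate attacks the internal terminus of the π-allyl unit. The product is (3S)-3-ethenyl-6,8-dimethoxy-3,4-dihydroisochromen-1-one A1, spatially the 3R series of 17; the descriptor changes because vinyl outranks C4. Cross-metathesis with undec-10-en-1-ol A3 (second-generation Grubbs catalyst), hydrogenation and chelation-directed removal of the C8 methyl group with BCl3 would finish the synthesis.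
- **Merits:** Ring B and the stereocentre come from one catalytic step on an achiral acid, the chain is attached late, and the sequence would be about three steps shorter than the nine proposed here.
- **Weak points:** The nucleophile is an electron-rich benzoic acid flanked by two ortho substituents. The product A1 holds an allylic C–O bond that the zerovalent palladium formed in each turnover could ionise again, with erosion of enantiopurity. The same bond is exposed to hydrogenolysis when the metathesis alkene is reduced. The two aryl ethers must be told apart at the very end by a Lewis acid in the presence of the lactone and the free alcohol.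
- **Comparison:** In step count and modularity this road is better. The chosen plan sets against it a stereocentre made by a ketone hydrogenation of very broad scope, a carbinol C–O bond that is never allylic, and phenols differentiated by alkylation instead of demethylation.

**Alternative 2:** The cut runs through ring A at C4a–C5 and C8–C8a and leaves ring B intact as a chiral unsaturated lactone.

- **Forward key step:** 1,3-dimethoxy-1-(trimethylsilyloxy)buta-1,3-diene A6 would add across the brominated alkene of (6R)-3-bromo-6-[11-(tert-butyldimethylsilyloxy)undecyl]-5,6-dihydro-2H-pyran-2-one A5. The nucleophilic CH2 terminus of the diene bonds to the β-carbon (future C4a) and the ketene acetal carbon to the brominated α-carbon (future C8a). Loss of HBr, silanol and methanol would aromatise the adduct to (3R)-3-[11-(tert-butyldimethylsilyloxy)undecyl]-8-hydroxy-6-methoxy-3,4-dihydroisochromen-1-one A4, one desilylation away from 17.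
- **Merits:** The arene arrives with the C6 methyl ether and the free C8 hydroxyl already in place, so no selective methylation is needed. In this respect it is better than the chosen plan, which spends step 8 on that task. The regiochemistry is fixed by the polarity of the two partners.
- **Weak points:** A bromo dihydropyranone is a much weaker dienophile than the halo quinones on which this benzannulation is usually run, so heating with an excess of a heat- and moisture-sensitive diene must be expected. HBr is set free next to a silyl ether. A5 itself needs some six steps (asymmetric allylation of a C12 aldehyde, acryloylation, ring-closing metathesis, bromination, dehydrobromination), so the route is as long as the chosen one or longer.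
- **Comparison:** The chosen plan closes the same ring intramolecularly, where reactivity is not in doubt, and reaches its cyclisation precursor in six steps from cheap materials.

**Alternative 3:** Ring B is traced back to a five-membered ketone. The C1–O2 and O2–C3 bonds are cut by removing the ring oxygen, giving racemic 2-(11-hydroxyundecyl)-5,7-dimethoxy-2,3-dihydro-1H-inden-1-one A8.

- **Forward key step:** A Baeyer–Villiger monooxygenase with NADPH and O2 would oxidise one enantiomer of A8 while the other racemises through its enol. Migration of the chain-bearing C2 with retention would give (3R)-3-(11-hydroxyundecyl)-6,8-dimethoxy-3,4-dihydroisochromen-1-one A7. Demethylation at C8 with BCl3 would give 17.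
- **Merits:** On paper this is the shortest road (four or five steps). It needs no protecting group on the primary alcohol and converts the whole racemate.
- **Weak points:** The enzyme has to accept a ketone with a long lipophilic chain and a methoxy group peri to the carbonyl. It also has to make the alkyl carbon migrate, although the electron-rich aryl group is the better migrating group in the non-enzymatic reaction and would give the isomeric dihydrocoumarin. Dynamic kinetic resolutions of this type are established for indanones with small 2-alkyl groups; for this substrate, enzyme screening or engineering would be part of the project. The selective demethylation remains.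
- **Comparison:** The chosen plan is longer, but none of its steps depends on finding a catalyst.

Key step: step 7

Assumption: methyl 3,5-dioxohexanoate 10 is taken as a purchasable compound; 10, 12 and 13 are written as keto tautomers although they will exist largely as enols.

## Route

Step 1
Reactants: 1 12-hydroxydodecanoic acid
Product: 3 12-(tert-butyldimethylsilyloxy)dodecanoic acid, via tert-butyldimethylsilyl 12-(tert-butyldimethylsilyloxy)dodecanoate 2 (not isolated)
Conditions: TBSCl (2.3 equiv), imidazole, DMF, rt; then K2CO3, MeOH–THF–H2O, rt; work-up at pH 4–5
Reagents that add atoms: tert-butyldimethylsilyl chloride, CC(C)(C)[Si](C)(C)Cl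
Why: Silylation of both the alcohol and the acid followed by selective hydrolysis of the far more labile silyl ester with mild aqueous carbonate should leave the primary silyl ether in place.

Step 2
Reactants: 3 12-(tert-butyldimethylsilyloxy)dodecanoic acid; 4 potassium methyl malonate
Product: 6 methyl 14-(tert-butyldimethylsilyloxy)-3-oxotetradecanoate, via 1-[12-(tert-butyldimethylsilyloxy)dodecanoyl]imidazole 5 (not isolated)
Conditions: CDI, THF, rt; then 4, MgCl2, Et3N, MeCN, rt to 40 °C; aq. citric acid work-up
Reagents that add atoms: none
Why: Masamune–Brooks homologation: the acyl imidazolide C-acylates the magnesium enolate of the malonate half-ester and decarboxylation gives the β-keto ester under nearly neutral conditions that a silyl ether tolerates.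

Step 3
Reactants: 6 methyl 14-(tert-butyldimethylsilyloxy)-3-oxotetradecanoate
Product: 7 methyl (3R)-14-(tert-butyldimethylsilyloxy)-3-hydroxytetradecanoate
Conditions: H2 (50 bar), RuCl2[(R)-BINAP] (0.5 mol%), degassed MeOH, 40 °C
Reagents that add atoms: none
Why: Noyori asymmetric hydrogenation of a β-keto ester: the substrate chelates divalent ruthenium through both carbonyl oxygens and the (R)-BINAP ligand exposes the ketone face whose reduction gives the (3R)-carbinol, the established sense for 3-oxoalkanoates with an unbranched chain. The moderate temperature is meant to spare the silyl ether from traces of HCl, and any primary hydroxyl set free would be silylated again in step 5.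

Step 4
Reactants: 7 methyl (3R)-14-(tert-butyldimethylsilyloxy)-3-hydroxytetradecanoate
Product: 8 (3R)-14-(tert-butyldimethylsilyloxy)-3-hydroxy-N-methoxy-N-methyltetradecanamide
Conditions: MeNHOMe·HCl, iPrMgCl, THF, −20 to 0 °C
Reagents that add atoms: N,O-dimethylhydroxylamine hydrochloride, CNOC.Cl
Why: Direct aminolysis of the ester by the chloromagnesium amide of N,O-dimethylhydroxylamine (Weinreb amide formation); the β-hydroxyl is present as its magnesium alkoxide, which disfavours enolisation and elimination, and no bond at the stereocentre is touched.

Step 5
Reactants: 8 (3R)-14-(tert-butyldimethylsilyloxy)-3-hydroxy-N-methoxy-N-methyltetradecanamide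
Product: 9 (3R)-3,14-bis(tert-butyldimethylsilyloxy)-N-methoxy-N-methyltetradecanamide
Conditions: TBSCl (1.5 equiv), imidazole, DMF, rt
Reagents that add atoms: tert-butyldimethylsilyl chloride, CC(C)(C)[Si](C)(C)Cl
Why: Standard silyl ether formation at the secondary alcohol; the excess of reagent also restores the primary silyl ether should any have been lost earlier.

Step 6
Reactants: 9 (3R)-3,14-bis(tert-butyldimethylsilyloxy)-N-methoxy-N-methyltetradecanamide; 10 methyl 3,5-dioxohexanoate
Product: 12 methyl (9R)-9,20-bis(tert-butyldimethylsilyloxy)-3,5,7-trioxoicosanoate, via trilithium trianion of methyl 3,5-dioxohexanoate 11 (not isolated)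
Conditions: 10 (1.5 equiv), LiN(iPr)2 (4.5 equiv), THF, 0 °C; then 9, −78 to 0 °C; then AcOH, −40 °C; used crude
Reagents that add atoms: none
Why: Acylation of a β-dicarbonyl polyanion at its last-formed and most nucleophilic terminal carbon (C6 of 11) by a Weinreb amide; the chelated tetrahedral adduct persists until the quench, so the acidic triketone never meets unreacted 11 and no second addition occurs. The silyl ethers are inert to the amide base, and a cold, weakly acidic quench is chosen to keep 12 from closing to a pyranone.

Step 7
Reactants: 12 methyl (9R)-9,20-bis(tert-butyldimethylsilyloxy)-3,5,7-trioxoicosanoate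
Product: 14 methyl 2-[(2R)-2,13-bis(tert-butyldimethylsilyloxy)tridecyl]-4,6-dihydroxybenzoate, via cyclic aldol adduct 13 (not isolated)
Conditions: K2CO3 (aq., 2 equiv), MeOH–THF, 0 °C to rt; then AcOH to pH 5
Reagents that add atoms: none
Why: In aqueous carbonate 12 is present as its enolates; C2, acidified by the ester and the C3 ketone, adds to the C7 ketone to give cyclohexanedione aldol 13, which loses water by E1cB and tautomerises at C3 and C5 to the arene, so the C2–C7 bond of the chain becomes the C4a–C8a bond of ring A. The closest known reaction type is the base-mediated aldol cyclisation of 3,5,7-triketo esters to β-resorcylate esters, a laboratory version of polyketide folding. Ring A closes in a 6-(enolexo)-exo-trig mode, which is stereoelectronically favoured. No stereocentre is created: the two ring stereocentres of 13 are transient and become sp2 carbons, and C9 of the chain, set in step 3, is a spectator. The step needs chemoselectivity for the C2-to-C7 aldol over the C6-to-C1 Claisen closure, over oxygen cyclisation to a pyranone and over β-elimination of the C9 silyloxy group. Mild aqueous base keeps expulsion of methoxide slow and avoids the acidic or dehydrating conditions under which pyranones form; the C7 ketone enolises toward the far more acidic C6 rather than toward C8, and silyloxide is a poor leaving group, so elimination should not compete. Aromatisation is irreversible and should pull the preceding equilibria through.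

Step 8
Reactants: 14 methyl 2-[(2R)-2,13-bis(tert-butyldimethylsilyloxy)tridecyl]-4,6-dihydroxybenzoate
Product: 15 methyl 2-[(2R)-2,13-bis(tert-butyldimethylsilyloxy)tridecyl]-6-hydroxy-4-methoxybenzoate
Conditions: MeI (1.1 equiv), K2CO3, acetone, rt
Reagents that add atoms: iodomethane, CI
Why: Williamson O-methylation; the 4-hydroxyl para to the ester is the more acidic and unencumbered phenol, whereas the 6-hydroxyl is tied up in a hydrogen bond to the ester carbonyl, so one equivalent of iodomethane should alkylate the 4-position only.

Step 9
Reactants: 15 methyl 2-[(2R)-2,13-bis(tert-butyldimethylsilyloxy)tridecyl]-6-hydroxy-4-methoxybenzoate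
Product: 17 (3R)-8-hydroxy-3-(11-hydroxyundecyl)-6-methoxy-3,4-dihydroisochromen-1-one, via seco diol ester 16 (not isolated)
Conditions: p-TsOH·H2O (0.2 equiv), MeOH–CH2Cl2, rt; then solvent exchange to PhMe, 60 °C
Reagents that add atoms: none
Why: Acid-catalysed methanolysis of both silyl ethers gives 16, whose secondary hydroxyl lies five atoms from the ester carbonyl and closes the six-membered lactone by intramolecular transesterification with loss of methanol. The closure cleaves the acyl–oxygen bond only, so the C3 configuration is retained, and removing methanol in the second stage should drive it to completion.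

## Compound list

1 | 12-hydroxydodecanoic acid | OCCCCCCCCCCCC(=O)O | starting material
2 | tert-butyldimethylsilyl 12-(tert-butyldimethylsilyloxy)dodecanoate | CC(C)(C)[Si](C)(C)OCCCCCCCCCCCC(=O)O[Si](C)(C)C(C)(C)C | intermediate
3 | 12-(tert-butyldimethylsilyloxy)dodecanoic acid | CC(C)(C)[Si](C)(C)OCCCCCCCCCCCC(=O)O | intermediate
4 | potassium methyl malonate | COC(=O)CC(=O)[O-].[K+] | starting material
5 | 1-[12-(tert-butyldimethylsilyloxy)dodecanoyl]imidazole | CC(C)(C)[Si](C)(C)OCCCCCCCCCCCC(=O)n1ccnc1 | intermediate
6 | methyl 14-(tert-butyldimethylsilyloxy)-3-oxotetradecanoate | COC(=O)CC(=O)CCCCCCCCCCCO[Si](C)(C)C(C)(C)C | intermediate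
7 | methyl (3R)-14-(tert-butyldimethylsilyloxy)-3-hydroxytetradecanoate | COC(=O)C[C@H](O)CCCCCCCCCCCO[Si](C)(C)C(C)(C)C | intermediate
8 | (3R)-14-(tert-butyldimethylsilyloxy)-3-hydroxy-N-methoxy-N-methyltetradecanamide | CON(C)C(=O)C[C@H](O)CCCCCCCCCCCO[Si](C)(C)C(C)(C)C | intermediate
9 | (3R)-3,14-bis(tert-butyldimethylsilyloxy)-N-methoxy-N-methyltetradecanamide | CON(C)C(=O)C[C@@H](CCCCCCCCCCCO[Si](C)(C)C(C)(C)C)O[Si](C)(C)C(C)(C)C | intermediate
10 | methyl 3,5-dioxohexanoate | COC(=O)CC(=O)CC(C)=O | starting material
11 | trilithium 2,4,6-trianion of methyl 3,5-dioxohexanoate | [Li+].[Li+].[Li+].[CH2-]C(=O)[CH-]C(=O)[CH-]C(=O)OC | intermediate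
12 | methyl (9R)-9,20-bis(tert-butyldimethylsilyloxy)-3,5,7-trioxoicosanoate | COC(=O)CC(=O)CC(=O)CC(=O)C[C@@H](CCCCCCCCCCCO[Si](C)(C)C(C)(C)C)O[Si](C)(C)C(C)(C)C | intermediate
13 | methyl 2-[(2R)-2,13-bis(tert-butyldimethylsilyloxy)tridecyl]-2-hydroxy-4,6-dioxocyclohexane-1-carboxylate (mixture at ring C1 and C2) | COC(=O)C1C(=O)CC(=O)CC1(O)C[C@@H](CCCCCCCCCCCO[Si](C)(C)C(C)(C)C)O[Si](C)(C)C(C)(C)C | intermediate
14 | methyl 2-[(2R)-2,13-bis(tert-butyldimethylsilyloxy)tridecyl]-4,6-dihydroxybenzoate | COC(=O)c1c(O)cc(O)cc1C[C@@H](CCCCCCCCCCCO[Si](C)(C)C(C)(C)C)O[Si](C)(C)C(C)(C)C | intermediate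
15 | methyl 2-[(2R)-2,13-bis(tert-butyldimethylsilyloxy)tridecyl]-6-hydroxy-4-methoxybenzoate | COC(=O)c1c(O)cc(OC)cc1C[C@@H](CCCCCCCCCCCO[Si](C)(C)C(C)(C)C)O[Si](C)(C)C(C)(C)C | intermediate
16 | methyl 2-[(2R)-2,13-dihydroxytridecyl]-6-hydroxy-4-methoxybenzoate | COC(=O)c1c(O)cc(OC)cc1C[C@@H](CCCCCCCCCCCO)O | intermediate
17 | (3R)-8-hydroxy-3-(11-hydroxyundecyl)-6-methoxy-3,4-dihydroisochromen-1-one | COc1cc(O)c2c(c1)C[C@@H](CCCCCCCCCCCO)OC2=O | target

## Step count and risks

Total step count: 9. Longest linear sequence: 9 steps, from 1 to 17; 4 and 10 are bought and enter in steps 2 and 6.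

**Step 7 (key step).**
- Risk: closure in the wrong mode. Acid traces or silica during handling of 12 can trigger oxygen cyclisation to a pyranone. Base that is too strong or contains chelating metal ions can favour the C6-to-C1 Claisen closure. Prolonged exposure to base before ring closure could also eliminate the C9 silyloxy group.
- Fallback (from 9, returning at 17): the ester terminus is masked as a dioxinone, which leaves no alkoxide leaving group for the Claisen mode and only one free phenol afterwards. Commercial 2,2,6-trimethyl-4H-1,3-dioxin-4-one would be acetylated at its methyl group through the lithium dienolate (LiN(SiMe3)2, acetyl chloride) to 2,2-dimethyl-6-(2-oxopropyl)-4H-1,3-dioxin-4-one F1. The dianion of F1 (LiN(iPr)2) would be acylated by 9 to 6-[(6R)-6,17-bis(tert-butyldimethylsilyloxy)-2,4-dioxoheptadecyl]-2,2-dimethyl-4H-1,3-dioxin-4-one F2. Et3N in CH2Cl2 should then bring about the same carbon–carbon aldol aromatisation to 5-[(2R)-2,13-bis(tert-butyldimethylsilyloxy)tridecyl]-7-hydroxy-2,2-dimethyl-4H-1,3-benzodioxin-4-one F3. Methylation of its only free phenol (MeI, K2CO3) gives 5-[(2R)-2,13-bis(tert-butyldimethylsilyloxy)tridecyl]-7-methoxy-2,2-dimethyl-4H-1,3-benzodioxin-4-one F4. Bu4NF in THF would remove both silyl groups, and the secondary alkoxide so released opens the dioxinone by acyl transfer with loss of acetone, giving 17.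

**Step 6.**
- Risk: proton transfer instead of acylation. If 11 deprotonates the α-methylene of 9, silyloxide can be eliminated. Incomplete trianion formation would lead to acylation at an internal carbon or on oxygen, and any excess LiN(iPr)2 can fragment the N-methoxy amide.
- Fallback (from 9, returning at 12): the carbon–carbon bond is made by aldol addition and the oxidation level is adjusted afterwards. Reduction of 9 with iBu2AlH gives (3R)-3,14-bis(tert-butyldimethylsilyloxy)tetradecanal F5. Addition of 11 to this aldehyde, which should outrun proton transfer, gives methyl (9R)-9,20-bis(tert-butyldimethylsilyloxy)-7-hydroxy-3,5-dioxoicosanoate F6 as a mixture at C7. Oxidation of the β-hydroxy ketone with Dess–Martin periodinane gives 12.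

**Step 3.**
- Risk: acid-promoted methanolysis of the primary silyl ether by traces of HCl from the catalyst, giving mixtures of silylated and free alcohol. Slow turnover at the low temperature chosen to prevent this is the accompanying risk.
- Fallback (from 6, returning at 9): the desilylation is accepted and made complete. Hydrogenation of 6 with the same catalyst in methanol containing a deliberate trace of HCl at higher temperature gives methyl (3R)-3,14-dihydroxytetradecanoate F7. Aminolysis as in step 4, with one further equivalent of iPrMgCl, gives (3R)-3,14-dihydroxy-N-methoxy-N-methyltetradecanamide F8. Silylation of both hydroxyls with excess TBSCl and imidazole gives 9. The step count is unchanged.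

**Step 8.**
- Risk: loss of selectivity between the two phenols. The ester of 14 has two ortho substituents and may twist out of the ring plane, which weakens the hydrogen bond that shields the 6-hydroxyl and allows double methylation.
- Fallback (from 14, returning at 17): the order of the last two steps is reversed. Acid treatment of 14 as in step 9 gives (3R)-6,8-dihydroxy-3-(11-hydroxyundecyl)-3,4-dihydroisochromen-1-one F9, in which the C8 hydroxyl is held in a strong peri hydrogen bond to the coplanar lactone carbonyl. One equivalent of MeI with K2CO3 in acetone should then methylate only the C6 hydroxyl and give 17.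

**Step 9.**
- Risk: stalling at the open hydroxy ester, because transesterification of a hindered, hydrogen-bonded benzoate is an equilibrium in methanol. At high concentration, intermolecular ester exchange through the primary alcohol could also occur.
- Fallback (from 15, returning at 17): the lactone is closed from the acid instead of the ester. Compound 15 is desilylated with acid in methanol to 16, which is isolated and saponified with aqueous LiOH, assisted by the neighbouring alkoxide, to 2-[(2R)-2,13-dihydroxytridecyl]-6-hydroxy-4-methoxybenzoic acid F10. On acidification this hydroxy acid should close irreversibly to the six-membered lactone 17.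

## Further compounds

F1 | step 7 | 2,2-dimethyl-6-(2-oxopropyl)-4H-1,3-dioxin-4-one | CC(=O)CC1=CC(=O)OC(C)(C)O1
F2 | step 7 | 6-[(6R)-6,17-bis(tert-butyldimethylsilyloxy)-2,4-dioxoheptadecyl]-2,2-dimethyl-4H-1,3-dioxin-4-one | CC1(C)OC(=O)C=C(CC(=O)CC(=O)C[C@@H](CCCCCCCCCCCO[Si](C)(C)C(C)(C)C)O[Si](C)(C)C(C)(C)C)O1
F3 | step 7 | 5-[(2R)-2,13-bis(tert-butyldimethylsilyloxy)tridecyl]-7-hydroxy-2,2-dimethyl-4H-1,3-benzodioxin-4-one | CC1(C)OC(=O)c2c(O1)cc(O)cc2C[C@@H](CCCCCCCCCCCO[Si](C)(C)C(C)(C)C)O[Si](C)(C)C(C)(C)C
F4 | step 7 | 5-[(2R)-2,13-bis(tert-butyldimethylsilyloxy)tridecyl]-7-methoxy-2,2-dimethyl-4H-1,3-benzodioxin-4-one | CC1(C)OC(=O)c2c(O1)cc(OC)cc2C[C@@H](CCCCCCCCCCCO[Si](C)(C)C(C)(C)C)O[Si](C)(C)C(C)(C)C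
F5 | step 6 | (3R)-3,14-bis(tert-butyldimethylsilyloxy)tetradecanal | O=CC[C@@H](CCCCCCCCCCCO[Si](C)(C)C(C)(C)C)O[Si](C)(C)C(C)(C)C
F6 | step 6 | methyl (9R)-9,20-bis(tert-butyldimethylsilyloxy)-7-hydroxy-3,5-dioxoicosanoate (mixture at C7) | COC(=O)CC(=O)CC(=O)CC(O)C[C@@H](CCCCCCCCCCCO[Si](C)(C)C(C)(C)C)O[Si](C)(C)C(C)(C)C
F7 | step 3 | methyl (3R)-3,14-dihydroxytetradecanoate | COC(=O)C[C@H](O)CCCCCCCCCCCO
F8 | step 3 | (3R)-3,14-dihydroxy-N-methoxy-N-methyltetradecanamide | CON(C)C(=O)C[C@H](O)CCCCCCCCCCCO
F9 | step 8 | (3R)-6,8-dihydroxy-3-(11-hydroxyundecyl)-3,4-dihydroisochromen-1-one | Oc1cc(O)c2c(c1)C[C@@H](CCCCCCCCCCCO)OC2=O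
F10 | step 9 | 2-[(2R)-2,13-dihydroxytridecyl]-6-hydroxy-4-methoxybenzoic acid | COc1cc(O)c(C(=O)O)c(C[C@@H](CCCCCCCCCCCO)O)c1
A1 | alternative 1 | (3S)-3-ethenyl-6,8-dimethoxy-3,4-dihydroisochromen-1-one | COc1cc(OC)c2c(c1)C[C@@H](C=C)OC2=O
A2 | alternative 1 | 2-(but-3-en-1-yl)-4,6-dimethoxybenzoic acid | COc1cc(OC)c(C(=O)O)c(CCC=C)c1
A3 | alternative 1 | undec-10-en-1-ol | OCCCCCCCCCC=C
A4 | alternative 2 | (3R)-3-[11-(tert-butyldimethylsilyloxy)undecyl]-8-hydroxy-6-methoxy-3,4-dihydroisochromen-1-one | COc1cc(O)c2c(c1)C[C@@H](CCCCCCCCCCCO[Si](C)(C)C(C)(C)C)OC2=O
A5 | alternative 2 | (6R)-3-bromo-6-[11-(tert-butyldimethylsilyloxy)undecyl]-5,6-dihydro-2H-pyran-2-one | O=C1O[C@H](CCCCCCCCCCCO[Si](C)(C)C(C)(C)C)CC=C1Br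
A6 | alternative 2 | 1,3-dimethoxy-1-(trimethylsilyloxy)buta-1,3-diene | C=C(OC)C=C(OC)O[Si](C)(C)C
A7 | alternative 3 | (3R)-3-(11-hydroxyundecyl)-6,8-dimethoxy-3,4-dihydroisochromen-1-one | COc1cc(OC)c2c(c1)C[C@@H](CCCCCCCCCCCO)OC2=O
A8 | alternative 3 | rac-2-(11-hydroxyundecyl)-5,7-dimethoxy-2,3-dihydro-1H-inden-1-one | COc1cc(OC)c2c(c1)CC(CCCCCCCCCCCO)C2=O
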